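**Strategy.** The synthesis rests on disconnecting the C4–C4a bond of ring C, so that ring A enters as a symmetric phloroglucinol ether and C3–C4 as a terminal alkyne. In the key step, gold-catalysed oxidation of a racemic aryl propargyl ether generates an α-oxo gold carbene at C4, which is captured by C4a, the electron-rich ring A carbon flanked by O1 and the C5 oxygen; one operation thus closes the pyran ring and installs the C3 carbonyl. The resulting flavan-3-one has a labile C2–H, and a dynamic kinetic asymmetric hydrogenation then sets C2 and C3 together as the cis (2R,3R) pair before galloylation and global debenzylation.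

Key step: step 6

Remarks on the chemistry:
- Flavan numbering is used throughout (O1, C2, C3, C4, C4a, C5–C8, C8a; ring A = benzo ring, ring B = 2-aryl group, ring C = pyran ring).
- Assumption: the (S)-xylbinap/(S)-daipen ruthenium catalyst of step 7 is taken to reduce the (2R)-ketone preferentially; if a trial shows the opposite sense, the mirror-image catalyst is used and nothing else changes.
- Assumption: compounds 1, 2, 6, 8, 10 and 14 are taken as commercially available.

**Step 1**
Reactants: 1 methyl 3,5-dihydroxy-4-methoxybenzoate; 2 benzyl bromide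
Product: 3 methyl 3,5-bis(benzyloxy)-4-methoxybenzoate
Conditions: BnBr (2.3 equiv), K2CO3, DMF, 60 °C
Reagents that add atoms: benzyl bromide (2), BrCc1ccccc1
Why: Williamson ether synthesis on the two equivalent phenols beside the methoxy group should proceed cleanly, the methyl ester being inert to carbonate.

**Step 2**
Reactants: 3 methyl 3,5-bis(benzyloxy)-4-methoxybenzoate
Product: 4 [3,5-bis(benzyloxy)-4-methoxyphenyl]methanol
Conditions: LiAlH4, THF, 0 °C to rt; H2O work-up
Reagents that add atoms: none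
Why: Hydride reduction of the ester to the primary alcohol should leave the aryl benzyl and methyl ethers untouched.

**Step 3**
Reactants: 4 [3,5-bis(benzyloxy)-4-methoxyphenyl]methanol
Product: 5 3,5-bis(benzyloxy)-4-methoxybenzaldehyde
Conditions: MnO2 (excess), CH2Cl2, rt
Reagents that add atoms: none
Why: Selective MnO2 oxidation of a benzylic alcohol should stop at the aldehyde without over-oxidation.

**Step 4**
Reactants: 5 3,5-bis(benzyloxy)-4-methoxybenzaldehyde; 6 ethynylmagnesium bromide
Product: 7 rac-1-[3,5-bis(benzyloxy)-4-methoxyphenyl]prop-2-yn-1-ol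
Conditions: HC≡CMgBr (1.3 equiv), THF, 0 °C to rt; H2O quench
Reagents that add atoms: ethynylmagnesium bromide (6), C#C[Mg]Br
Why: 1,2-Addition of the alkynyl Grignard reagent to the aldehyde should give the propargylic alcohol, deliberately as a racemate because C2 is set later.

**Step 5**
Reactants: 7 rac-1-[3,5-bis(benzyloxy)-4-methoxyphenyl]prop-2-yn-1-ol; 8 3,5-bis(benzyloxy)phenol
Product: 9 rac-1,3-bis(benzyloxy)-5-({1-[3,5-bis(benzyloxy)-4-methoxyphenyl]prop-2-yn-1-yl}oxy)benzene
Conditions: PPh3, DIAD, THF, 0 °C to rt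
Reagents that add atoms: 3,5-bis(benzyloxy)phenol (8), Oc1cc(OCc2ccccc2)cc(OCc2ccccc2)c1
Why: Mitsunobu etherification should join the phenol oxygen to the activated propargylic carbon, and the configuration of this centre is irrelevant because the material is racemic and C2 is fixed in step 7.

**Step 6**
Reactants: 9 rac-1,3-bis(benzyloxy)-5-({1-[3,5-bis(benzyloxy)-4-methoxyphenyl]prop-2-yn-1-yl}oxy)benzene; 10 2,6-dichloropyridine N-oxide
Product: 12 rac-5,7-bis(benzyloxy)-2-[3,5-bis(benzyloxy)-4-methoxyphenyl]chroman-3-one, via α-oxo gold carbene 11 (not isolated)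
Conditions: Me4tBuXPhosAuCl/AgNTf2 (5 mol %), 10 (1.5 equiv), ClCH2CH2Cl, rt
Reagents that add atoms: 2,6-dichloropyridine N-oxide (10), [O-][n+]1c(Cl)cccc1Cl
Why: Cationic monovalent gold activates the terminal alkyne of 9, the N-oxide oxygen of 10 adds to the internal alkyne carbon (future C3), and N–O cleavage releases 2,6-dichloropyridine to give the α-oxo gold carbene 11 with the carbene at the terminal carbon (future C4). The carbene carbon is then attacked by the ortho carbon of the phloroglucinol ring (future C4a), and rearomatisation with protodeauration should give the chroman-3-one; the closest known reaction type is the gold-catalysed oxidative cyclisation of aryl propargyl ethers to chroman-3-ones. The pyran ring closes in a 6-exo Friedel–Crafts mode at the carbene carbon. No new stereocentre is formed; C2 is carried as a racemate and becomes enolisable on purpose. The step needs alkyne oxidation to outrun direct 6-endo-dig hydroarylation and needs oxygen delivery to the internal carbon; the bulky biaryl phosphine, the excess of a non-basic N-oxide and the Markovnikov bias of a terminal alkyne should secure this. Site selectivity on ring A is not an issue, because the two carbons ortho to the ether oxygen are equivalent by symmetry and the para carbon cannot reach the carbene.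

**Step 7**
Reactants: 12 rac-5,7-bis(benzyloxy)-2-[3,5-bis(benzyloxy)-4-methoxyphenyl]chroman-3-one
Product: 13 (2R,3R)-5,7-bis(benzyloxy)-2-[3,5-bis(benzyloxy)-4-methoxyphenyl]chroman-3-ol
Conditions: H2 (30 atm), RuCl2[(S)-xylbinap][(S)-daipen] (0.5 mol %), t-BuOK (20 mol %), i-PrOH/toluene, rt
Reagents that add atoms: none
Why: In this Noyori-type asymmetric hydrogenation under dynamic kinetic resolution, t-BuOK should equilibrate the enantiomers of 12 through the C2 enolate (C2–H is α to the ketone, benzylic and α to oxygen) while the chiral divalent ruthenium hydride reduces the (2R)-ketone faster and delivers hydride to the C3 carbonyl face anti to the C2 aryl group, so that C2 is fixed by the resolution and C3 by catalyst control reinforced by the substrate, giving the cis (2R,3R) alcohol.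

**Step 8**
Reactants: 13 (2R,3R)-5,7-bis(benzyloxy)-2-[3,5-bis(benzyloxy)-4-methoxyphenyl]chroman-3-ol; 14 3,4,5-tris(benzyloxy)benzoyl chloride
Product: 15 (2R,3R)-5,7-bis(benzyloxy)-2-[3,5-bis(benzyloxy)-4-methoxyphenyl]chroman-3-yl 3,4,5-tris(benzyloxy)benzoate
Conditions: Et3N, DMAP (cat.), CH2Cl2, 0 °C to rt
Reagents that add atoms: 3,4,5-tris(benzyloxy)benzoyl chloride (14), O=C(Cl)c1cc(OCc2ccccc2)c(OCc2ccccc2)c(OCc2ccccc2)c1
Why: DMAP-catalysed acylation through the acylpyridinium ion should esterify the hindered axial C3 hydroxyl with retention, since no C–O bond at a stereocentre is broken.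

**Step 9**
Reactants: 15 (2R,3R)-5,7-bis(benzyloxy)-2-[3,5-bis(benzyloxy)-4-methoxyphenyl]chroman-3-yl 3,4,5-tris(benzyloxy)benzoate
Product: 16 4'-O-methylepigallocatechin-3-O-gallate
Conditions: H2 (1 atm), Pd(OH)2/C, THF/MeOH, rt
Reagents that add atoms: none
Why: Neutral catalytic hydrogenolysis should remove all seven benzyl ethers while the aryl ester, the methyl ether and both stereocentres are retained.

**Compound list**

1 | methyl 3,5-dihydroxy-4-methoxybenzoate | COC(=O)c1cc(O)c(OC)c(O)c1 | starting material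
2 | benzyl bromide | BrCc1ccccc1 | starting material
3 | methyl 3,5-bis(benzyloxy)-4-methoxybenzoate | COC(=O)c1cc(OCc2ccccc2)c(OC)c(OCc2ccccc2)c1 | intermediate
4 | [3,5-bis(benzyloxy)-4-methoxyphenyl]methanol | OCc1cc(OCc2ccccc2)c(OC)c(OCc2ccccc2)c1 | intermediate
5 | 3,5-bis(benzyloxy)-4-methoxybenzaldehyde | O=Cc1cc(OCc2ccccc2)c(OC)c(OCc2ccccc2)c1 | intermediate
6 | ethynylmagnesium bromide | C#C[Mg]Br | starting material
7 | rac-1-[3,5-bis(benzyloxy)-4-methoxyphenyl]prop-2-yn-1-ol (racemate) | C#CC(O)c1cc(OCc2ccccc2)c(OC)c(OCc2ccccc2)c1 | intermediate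
8 | 3,5-bis(benzyloxy)phenol | Oc1cc(OCc2ccccc2)cc(OCc2ccccc2)c1 | starting material
9 | rac-1,3-bis(benzyloxy)-5-({1-[3,5-bis(benzyloxy)-4-methoxyphenyl]prop-2-yn-1-yl}oxy)benzene (racemate) | C#CC(Oc1cc(OCc2ccccc2)cc(OCc2ccccc2)c1)c1cc(OCc2ccccc2)c(OC)c(OCc2ccccc2)c1 | intermediate
10 | 2,6-dichloropyridine N-oxide | [O-][n+]1c(Cl)cccc1Cl | starting material
11 | α-oxo gold carbene (cationic, Me4tBuXPhos on gold, NTf2 counter-ion; carbene at the terminal carbon, ketone at the former internal alkyne carbon; racemic) | O=C(C=[Au][P+](C(C)(C)C)(C(C)(C)C)c1c(C)c(C)c(C)c(C)c1-c1c(C(C)C)cc(C(C)C)cc1C(C)C)C(Oc1cc(OCc2ccccc2)cc(OCc2ccccc2)c1)c1cc(OCc2ccccc2)c(OC)c(OCc2ccccc2)c1.[N-](S(=O)(=O)C(F)(F)F)S(=O)(=O)C(F)(F)F | intermediate (not isolated)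
12 | rac-5,7-bis(benzyloxy)-2-[3,5-bis(benzyloxy)-4-methoxyphenyl]chroman-3-one (racemic flavan-3-one) | O=C1Cc2c(OCc3ccccc3)cc(OCc3ccccc3)cc2OC1c1cc(OCc2ccccc2)c(OC)c(OCc2ccccc2)c1 | intermediate
13 | (2R,3R)-5,7-bis(benzyloxy)-2-[3,5-bis(benzyloxy)-4-methoxyphenyl]chroman-3-ol (2,3-cis) | COc1c(OCc2ccccc2)cc([C@H]2Oc3cc(OCc4ccccc4)cc(OCc4ccccc4)c3C[C@H]2O)cc1OCc1ccccc1 | intermediate
14 | 3,4,5-tris(benzyloxy)benzoyl chloride | O=C(Cl)c1cc(OCc2ccccc2)c(OCc2ccccc2)c(OCc2ccccc2)c1 | starting material
15 | (2R,3R)-5,7-bis(benzyloxy)-2-[3,5-bis(benzyloxy)-4-methoxyphenyl]chroman-3-yl 3,4,5-tris(benzyloxy)benzoate | COc1c(OCc2ccccc2)cc([C@H]2Oc3cc(OCc4ccccc4)cc(OCc4ccccc4)c3C[C@H]2OC(=O)c2cc(OCc3ccccc3)c(OCc3ccccc3)c(OCc3ccccc3)c2)cc1OCc1ccccc1 | intermediate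
16 | 4'-O-methylepigallocatechin-3-O-gallate, (2R,3R)-5,7-dihydroxy-2-(3,5-dihydroxy-4-methoxyphenyl)chroman-3-yl 3,4,5-trihydroxybenzoate | COc1c(O)cc([C@H]2Oc3cc(O)cc(O)c3C[C@H]2OC(=O)c2cc(O)c(O)c(O)c2)cc1O | target

**Totals**

Total step count: 9. Longest linear sequence: 9 steps (1 to 16); compounds 2, 6, 8, 10 and 14 enter as purchased materials.

**Steps most likely to fail**

Step 6 (key step). The very electron-rich ring A may attack the gold-activated alkyne directly (6-endo-dig hydroarylation) before oxygen transfer, the propargylic–benzylic C–O bond may ionise under gold, or the carbene may be oxidised a second time. The fallback sets out from 9 and comes back at 12, and it closes the same C4–C4a bond without oxidant. Treatment of 9 with Ph3PAuNTf2 in CH2Cl2 at rt should give rac-5,7-bis(benzyloxy)-2-[3,5-bis(benzyloxy)-4-methoxyphenyl]-2H-chromene F1. Hydroboration with BH3·THF followed by NaOH/H2O2 should place the hydroxyl at C3, anti to the C2 aryl group, and give rac-2,3-trans-5,7-bis(benzyloxy)-2-[3,5-bis(benzyloxy)-4-methoxyphenyl]chroman-3-ol F2. Dess–Martin periodinane in CH2Cl2 should then oxidise F2 to ketone 12.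

Step 7. Enolisation may run mainly towards C4, so that C2 racemises more slowly than the ketone is reduced, or the catalyst may discriminate the enantiomers poorly; either process would erode enantiomeric purity or give trans alcohol. The fallback sets out from 12 and comes back at 13, replacing asymmetric catalysis by substrate-controlled reduction and classical resolution. LiBH(s-Bu)3 (L-Selectride) in THF at −78 °C should attack anti to the C2 aryl group and give rac-cis-5,7-bis(benzyloxy)-2-[3,5-bis(benzyloxy)-4-methoxyphenyl]chroman-3-ol F3. Esterification with (S)-2-methoxy-2-phenylacetic acid (DCC, DMAP, CH2Cl2) should give two diastereomers, the (2R,3R)-chroman-3-yl (S)-2-methoxy-2-phenylacetate F4 and the (2S,3S)-chroman-3-yl (S)-2-methoxy-2-phenylacetate F5, to be separated by chromatography or crystallisation. LiOH in THF/MeOH/H2O should cleave F4 to 13.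

Step 5. The activated propargylic–benzylic alcohol may ionise, which would lead to C-alkylation of the electron-rich phenol or to elimination in place of O-alkylation. The fallback sets out from 7 and comes back at 9, replacing the Mitsunobu reaction by copper-catalysed propargylic substitution. Acetylation (Ac2O, Et3N, DMAP, CH2Cl2) should give rac-1-[3,5-bis(benzyloxy)-4-methoxyphenyl]prop-2-yn-1-yl acetate F6. With phenol 8, [Cu(MeCN)4]BF4 (monovalent copper), 2,6-bis(4,4-dimethyl-4,5-dihydro-1,3-oxazol-2-yl)pyridine and i-Pr2NEt in MeOH at 0 °C, F6 should react through a copper allenylidene, which directs the phenol oxygen to the propargylic carbon and gives 9.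

**Further compounds**

F1 | step 6 | rac-5,7-bis(benzyloxy)-2-[3,5-bis(benzyloxy)-4-methoxyphenyl]-2H-chromene (racemate) | COc1c(OCc2ccccc2)cc(C2C=Cc3c(OCc4ccccc4)cc(OCc4ccccc4)cc3O2)cc1OCc1ccccc1
F2 | step 6 | rac-2,3-trans-5,7-bis(benzyloxy)-2-[3,5-bis(benzyloxy)-4-methoxyphenyl]chroman-3-ol (racemate, both enantiomers written) | COc1c(OCc2ccccc2)cc([C@H]2Oc3cc(OCc4ccccc4)cc(OCc4ccccc4)c3C[C@@H]2O)cc1OCc1ccccc1.COc1c(OCc2ccccc2)cc([C@@H]2Oc3cc(OCc4ccccc4)cc(OCc4ccccc4)c3C[C@H]2O)cc1OCc1ccccc1
F3 | step 7 | rac-cis-5,7-bis(benzyloxy)-2-[3,5-bis(benzyloxy)-4-methoxyphenyl]chroman-3-ol (racemate, both enantiomers written) | COc1c(OCc2ccccc2)cc([C@H]2Oc3cc(OCc4ccccc4)cc(OCc4ccccc4)c3C[C@H]2O)cc1OCc1ccccc1.COc1c(OCc2ccccc2)cc([C@@H]2Oc3cc(OCc4ccccc4)cc(OCc4ccccc4)c3C[C@@H]2O)cc1OCc1ccccc1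
F4 | step 7 | (2R,3R)-5,7-bis(benzyloxy)-2-[3,5-bis(benzyloxy)-4-methoxyphenyl]chroman-3-yl (S)-2-methoxy-2-phenylacetate | COc1c(OCc2ccccc2)cc([C@H]2Oc3cc(OCc4ccccc4)cc(OCc4ccccc4)c3C[C@H]2OC(=O)[C@@H](OC)c2ccccc2)cc1OCc1ccccc1
F5 | step 7 | (2S,3S)-5,7-bis(benzyloxy)-2-[3,5-bis(benzyloxy)-4-methoxyphenyl]chroman-3-yl (S)-2-methoxy-2-phenylacetate | COc1c(OCc2ccccc2)cc([C@@H]2Oc3cc(OCc4ccccc4)cc(OCc4ccccc4)c3C[C@@H]2OC(=O)[C@@H](OC)c2ccccc2)cc1OCc1ccccc1
F6 | step 5 | rac-1-[3,5-bis(benzyloxy)-4-methoxyphenyl]prop-2-yn-1-yl acetate (racemate) | C#CC(OC(C)=O)c1cc(OCc2ccccc2)c(OC)c(OCc2ccccc2)c1
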